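## Structural features

The target is an all-E C40 carotenoid tetrol: a chain of eight conjugated C=C bonds (C7 to C9′) with methyl branches at C9, C13, C13′ and C9′ joins two different end groups. Ring A is a cyclohexane with hydroxyls at C3 (S), C5 (R) and C6 (R); C5 and C6 are adjacent, fully substituted and carry trans-diaxial hydroxyls, C3–OH is cis to C6–OH, and C6 is also the tertiary allylic carbon where the chain begins. At the other end ring B (a cyclohexane, C3′–OH, S) is fused through C5′–C6′ to ring C, a 2,5-dihydrofuran whose oxygen bridges the quaternary C5′ (R) and the doubly allylic C8′ (S), with the chain at C8′ cis to the C5′ methyl. The fragile parts are the polyene (light, oxygen, acid), the C6–O bond (its cation is delocalised into the chain) and the C8′–O bond (acids and Lewis acids open ring C and scramble C8′). The real difficulties are the trans 5,6-diol with the right relation to C3, the C8′ centre that no neighbouring stereocentre controls, and four trisubstituted E alkenes in a convergent assembly. The key step exploits C9 of the ring-A side chain: a methyl-branched E-alkene carbon next to the C10–C11 single bond, which is what syn addition of methyl and metal across a terminal C9≡C10 alkyne leaves once the metal on C10 is exchanged for C11.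

## Logic of the disconnections

The four O–Si bonds of 34 are cut last to give 35. Silyl ethers come off with fluoride and no acid, so neither C8′ nor the C6–O bond is put at risk. The forward step must clear two tertiary triethylsilyl and two secondary tert-butyldimethylsilyl ethers with one reagent.

34 is cut at C15=C15′ into 18 and 32. This gives two C20 halves and puts the new double bond where a Z isomer reverts to E most easily. The forward step must join a sulfonyl carbanion to a polyenal without touching C8′ and must end all-E.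

18 goes back through 17 and 16 to 15 by exchanging C15–S for C15–O and the C15 alcohol for the ester. These are functional-group changes only. They demand a 1,2-reduction, a thioetherification without allylic shift, and a sulfur oxidation that spares four C=C bonds.

15 is cut at C10–C11 and at the C9–methyl bond, which gives 11, 13 and a methyl group from the aluminium reagent. The cut lies beside the methyl-branched C9, so the branch carbon need not be in either fragment, and the tetraene falls into an enyne and a dienoate of similar size. The forward step must add methyl and metal syn with methyl on C9, keep every double bond E, and spare the tertiary allylic C6–O bond.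

13 is cut at C11=C12 to 12, which is commercial. One carbon bearing iodine is removed. The forward step must give the E iodoalkene.

11 is cut at C8–C9 to 10 and an ethynyl metal, and 10 at C7=C8 to 9. Two and then one carbon are removed with reagents that fix E geometry, leaving a C10 ring aldehyde. The demand is E selectivity on a hindered aldehyde without α-hydrogen.

9 goes back to 8 and 7 by changing C7 from aldehyde to silyl ether to alcohol and by cutting three O–Si bonds. The aldehyde thus appears only after both tertiary hydroxyls are masked, which excludes retro-aldol cleavage of C5–C6. The forward steps must silylate two hindered tertiary alcohols and then oxidise only the primary position.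

7 is cut at the C5–O bond of its C5 hydroxyl to 6, and 6 at both epoxide C–O bonds to 5. An epoxide cis to the C3 oxygen, opened at C5 with inversion, is the direct source of a trans-diaxial 5,6-diol with C6–O cis to C3–O. The forward steps need reagent-controlled facial selectivity and attack of water at C5, not C6.

5 is cut at C6–C7 through 4 to 3, 3 at its O–S bond to 2, and 2 at its O–Si bond to 1, which is commercial and enantiopure. The ring, C3 and the three ring methyls all come from 1. The demand is enolisation toward C5 (the only side with a hydrogen) and carbonylation of a tetrasubstituted enol triflate.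

32 goes back through 31 and 30 to 28 and 29 by a cut at C11′=C12′ and two redox changes at C15′. 29 is commercial and brings C12′–C15′ with the C13′ methyl, so the ring-bearing piece shrinks to C15. The forward olefination must give E at C11′=C12′ and C13′=C14′ and must not deprotonate C8′.

28 goes back to 27 by the oxidation level at C11′, and 27 is cut at O–C8′ to 26. Opening ring C turns the C8′ stereocentre into an allene axis at C6′=C7′=C8′. The forward ring closure must copy the axis into C8′ without loss.

26 is cut at C8′–H with re-formation of the C6′–O bond, which leads through 25 to 24. The axis is thereby traced to the C6′ centre of an epoxide, and the ester reduction comes in the same operation. The demand is hydride delivery to C8′ on the side of the breaking C6′–O bond.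

24 is cut at C8′–C9′ to 21 and 23, and 23 at its O–S bond to 22, which is commercial. This separates the ring from a C4 unit of fixed E geometry. The forward steps need an E-selective enol triflation and a coupling that leaves the epoxide intact.

21 is cut at C7′≡C8′ to 20, 20 goes back to 19 by oxidation level, and 19 is cut at both epoxide C–O bonds to 5. Both halves of the target therefore share 1 to 5 and differ only in the tartrate used. The demand is epoxidation on the face opposite to the C3′ oxygen.

## Other disconnections considered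

Alternative 1: The cut goes through the C3–O and C6–O bonds of ring A, a retro-[4+2] leading to the achiral diene A1. Forward, singlet oxygen (O2, rose bengal, visible light) would add suprafacially across C3 and C6 of A1 and close the 2,3-dioxabicyclo[2.2.2]octene A2.
- In its favour: two of the three ring oxygens arrive in one step, their cis relation is enforced by the bicycle, and no palladium, CO or triflate is needed.
- Against it here: A1 has no stereocentre, so A2 would form as a racemate and the required enantiomer would need a resolution or a chiral auxiliary. After O–O cleavage the C4=C5 bond must still be hydrated with oxygen on C5 trans to both existing oxygens, and the peroxide invites base-induced fragmentation.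
- Structure: both plans converge on a C10 ring with CH2O at C6, such as 7, and the alternative could feed the same step 12.
- Mechanism: the pericyclic step is better than step 5 at securing the cis C3/C6 relation, which in the chosen plan rests on a tartrate working against the substrate.
- Step economy: about equal up to the stage of 7. The chosen plan takes C3 from 1 as a single enantiomer and loses nothing to resolution, which decides the matter for a single-enantiomer target.

Alternative 2: The cut is the O–C8′ bond of ring C, leading to the silylated allenol A3. Forward, Ph3PAuCl with AgBF4 (monovalent gold) would activate the C7′=C8′ bond, the C5′ hydroxyl would add to C8′ anti to gold, and protodeauration would give the furanoid bis-silyl ether A4.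
- In its favour: the allene axis is copied into C8′, the catalyst loading is low, and the reaction should be fast at room temperature.
- Against it here: it addresses only the furanoid half, so the C9 branch and the C10–C11 bond would still need other chemistry. Cationic gold can flatten an allene axis through an allyl-cation-like complex, and acid formed from AgBF4 and traces of water threatens C8′. A3 needs one silylation more than 26, and A4 a selective desilylation later.
- Structure and mechanism: the alternative is the equal of step 22, which closes the same bond by the same anti oxymetalation with AgNO3 on 26.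
- Catalyst turnover: the alternative is better.
- Step economy: the chosen plan is two protecting-group operations shorter and uses the less acidic metal. The two are complementary, not rivals, since this ring closure cannot replace step 12.

Alternative 3: The cut is the C5–O bond of ring A, formed from the carbonyl oxygen of a C7 tert-butyl carbonate, A5, instead of from water. Forward, BF3·OEt2 would activate the epoxide of A5, the carbonate oxygen would attack C5 from the face opposite to the epoxide oxygen, and loss of the tert-butyl group would leave the six-membered cyclic carbonate A6 with free C6–OH.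
- In its favour: the tether fixes both the site (C5, six-membered ring) and the inversion.
- Against it here: two more steps (carbonate formation and cleavage), a strong Lewis acid beside a silyl ether, and possible loss of the tert-butyl group before cyclisation.
- Structure: A5 would come from 6 and A6 would give 7 on methanolysis, so both plans pass through the same numbered compounds; here the two are equal.
- Mechanism: the relay is better than step 6 in stereochemical certainty, because step 6 depends on water attacking a protonated tetrasubstituted epoxide faster than it ionises.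
- Step economy: the chosen plan is two steps shorter. The tethered-oxygen idea is kept as the fallback for step 6.

Key step: step 12

Remarks on the chemistry:
- Carotenoid numbering is used for all intermediates (C7 is the carbon on C6; primes mark the furanoid half).
- By this count 11 has thirteen skeletal carbons (a C13 enyne) and 15 has four C=C bonds (a C20 tetraenoate).
- The C3 descriptor changes from R to S when C5 becomes oxygenated; this is a priority change, not an inversion.
- Assumption: iBu2AlH opens the alkynyl epoxide 24 by hydride delivery on the side of the breaking C–O bond (syn SN2′).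
- 1, 12, 22 and 29 are commercial.

Step 1
Reactants: 1 (4R,6R)-4-hydroxy-2,2,6-trimethylcyclohexan-1-one
Product: 2 (4R,6R)-4-(tert-butyldimethylsilyloxy)-2,2,6-trimethylcyclohexan-1-one
Conditions: tBuMe2SiCl, imidazole, DMF, rt
Reagents that add atoms: tert-butyldimethylsilyl chloride, CC(C)(C)[Si](C)(C)Cl
Why: Imidazole-promoted silylation of the only hydroxyl (silyl ether formation); no stereocentre is touched.

Step 2
Reactants: 2 (4R,6R)-4-(tert-butyldimethylsilyloxy)-2,2,6-trimethylcyclohexan-1-one
Product: 3 (4R)-4-(tert-butyldimethylsilyloxy)-2,6,6-trimethylcyclohex-1-en-1-yl trifluoromethanesulfonate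
Conditions: LiN(iPr)2, THF, −78 °C; PhNTf2, −78 °C → rt
Reagents that add atoms: N-phenylbis(trifluoromethanesulfonimide), O=S(=O)(N(c1ccccc1)S(=O)(=O)C(F)(F)F)C(F)(F)F
Why: Only C5 carries an α-hydrogen (C1 is quaternary), so a single enolate forms and is triflated on oxygen (enol triflate formation); the C5 centre is removed on purpose and C3 stays.

Step 3
Reactants: 3 (4R)-4-(tert-butyldimethylsilyloxy)-2,6,6-trimethylcyclohex-1-en-1-yl trifluoromethanesulfonate
Product: 4 methyl (4R)-4-(tert-butyldimethylsilyloxy)-2,6,6-trimethylcyclohex-1-ene-1-carboxylate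
Conditions: CO (1 atm), Pd(OAc)2 (5 mol%), PPh3 (10 mol%), Et3N, MeOH–DMF, 60 °C
Reagents that add atoms: carbon monoxide, [C-]#[O+]; methanol, CO
Why: Oxidative addition of the enol triflate to zerovalent palladium, CO insertion and methanolysis (palladium-catalysed alkoxycarbonylation) form the C6–C7 bond; no stereocentre is involved.

Step 4
Reactants: 4 methyl (4R)-4-(tert-butyldimethylsilyloxy)-2,6,6-trimethylcyclohex-1-ene-1-carboxylate
Product: 5 [(4R)-4-(tert-butyldimethylsilyloxy)-2,6,6-trimethylcyclohex-1-en-1-yl]methanol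
Conditions: iBu2AlH, CH2Cl2, −78 → 0 °C; aq. potassium sodium tartrate
Reagents that add atoms: none
Why: 1,2-Reduction of the conjugated ester to the allylic alcohol by the aluminium hydride; the silyl ether and the tetrasubstituted alkene are inert.

Step 5
Reactants: 5 [(4R)-4-(tert-butyldimethylsilyloxy)-2,6,6-trimethylcyclohex-1-en-1-yl]methanol
Product: 6 [(1S,4S,6S)-4-(tert-butyldimethylsilyloxy)-2,2,6-trimethyl-7-oxabicyclo[4.1.0]heptan-1-yl]methanol (5,6-epoxide cis to the C3 silyloxy group)
Conditions: tBuOOH, Ti(OiPr)4 (10 mol%), L-(+)-diethyl tartrate (12 mol%), 4 Å molecular sieves, CH2Cl2, −20 °C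
Reagents that add atoms: tert-butyl hydroperoxide, CC(C)(C)OO
Why: Katsuki–Sharpless asymmetric epoxidation: the allylic alcohol binds titanium and the L-(+)-tartrate should direct oxygen to the face of C5=C6 cis to the C3 silyloxy group, setting C5 and C6 together under reagent control.

Step 6
Reactants: 6 [(1S,4S,6S)-4-(tert-butyldimethylsilyloxy)-2,2,6-trimethyl-7-oxabicyclo[4.1.0]heptan-1-yl]methanol
Product: 7 (1S,2R,4S)-4-(tert-butyldimethylsilyloxy)-1-(hydroxymethyl)-2,6,6-trimethylcyclohexane-1,2-diol (5,6-diol trans, C6–OH cis to C3–O)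
Conditions: HClO4 (cat.), THF–H2O (4:1), 0 °C
Reagents that add atoms: water, O
Why: Acid-catalysed epoxide hydrolysis: water should attack the protonated epoxide at C5 (tertiary, remote from the electron-poor CH2OH carbon, trans-diaxial opening by the Fürst–Plattner rule) with inversion, so C5–OH ends trans to C6–OH while C6–O keeps its cis relation to C3–O.

Step 7
Reactants: 7 (1S,2R,4S)-4-(tert-butyldimethylsilyloxy)-1-(hydroxymethyl)-2,6,6-trimethylcyclohexane-1,2-diol
Product: 8 tris(triethylsilyl) ether of 7 (Et3SiO at C5, C6 and C7)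
Conditions: Et3SiOTf (5 equiv), 2,6-lutidine, CH2Cl2, −78 °C → rt
Reagents that add atoms: triethylsilyl trifluoromethanesulfonate, CC[Si](CC)(CC)OS(=O)(=O)C(F)(F)F
Why: Silyl triflate with a hindered pyridine silylates tertiary alcohols (silyl ether formation); all three hydroxyls are capped in one operation so that the later aldehyde has no free β-hydroxyl, and the C6 hydroxyl may need the excess reagent and room temperature.

Step 8
Reactants: 8 tris(triethylsilyl) ether of 7
Product: 9 (1R,2R,4S)-4-(tert-butyldimethylsilyloxy)-2,6,6-trimethyl-1,2-bis(triethylsilyloxy)cyclohexane-1-carbaldehyde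
Conditions: (COCl)2, DMSO, CH2Cl2, −78 → −40 °C; Et3N, → 0 °C
Reagents that add atoms: none
Why: Under Swern conditions the chlorosulfonium salt cleaves only the primary triethylsilyl ether and the resulting alkoxysulfonium ion collapses to the aldehyde (oxidative desilylation, Swern oxidation); tertiary Et3Si and secondary tBuMe2Si ethers stay, and 9 can neither epimerise (no α-hydrogen) nor undergo retro-aldol cleavage (C5–O silylated).

Step 9
Reactants: 9 (1R,2R,4S)-4-(tert-butyldimethylsilyloxy)-2,6,6-trimethyl-1,2-bis(triethylsilyloxy)cyclohexane-1-carbaldehyde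
Product: 10 (E)-iodoalkene with the ring of 9 and (E)-CH=CHI at C6 (3S,5R,6R)
Conditions: CrCl2, CHI3, THF, 0 °C → rt
Reagents that add atoms: iodoform, IC(I)I
Why: Takai olefination: the geminal dichromium species from CHI3 and CrCl2 adds to the aldehyde and eliminates with the iodine anti to the bulky ring, which should give the E iodoalkene; silyl ethers are inert to CrCl2.

Step 10
Reactants: 10 (E)-iodoalkene with (E)-CH=CHI at C6
Product: 11 C13 ring enyne with (E)-CH=CH–C≡CH at C6 (3S,5R,6R; O-SiEt3 at C5 and C6, O-SitBuMe2 at C3)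
Conditions: HC≡CMgBr, ZnBr2, THF, 0 °C; then 10, Pd(PPh3)4 (5 mol%), rt
Reagents that add atoms: ethynylmagnesium bromide, C#C[Mg]Br
Why: Negishi coupling of the alkenyl iodide with ethynylzinc bromide, made in the flask from the Grignard reagent and ZnBr2, under zerovalent palladium gives the terminal enyne directly with retention of the E geometry, so no alkyne protecting group has to be removed.

Step 11
Reactants: 12 ethyl (2E)-3-methyl-4-oxobut-2-enoate
Product: 13 ethyl (2E,4E)-5-iodo-3-methylpenta-2,4-dienoate
Conditions: CrCl2, CHI3, THF, 0 °C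
Reagents that add atoms: iodoform, IC(I)I
Why: Takai olefination of the enal, E-selective as in step 9; the ester and the existing E double bond are not affected.

Step 12
Reactants: 11 C13 ring enyne; 13 ethyl (2E,4E)-5-iodo-3-methylpenta-2,4-dienoate
Product: 15 silylated ring-A C20 tetraenoate (ethyl (2E,4E,6E,8E)-3,7-dimethyl-9-[ring A]nona-2,4,6,8-tetraenoate; 3S,5R,6R), via dienylalane 14 (not isolated)
Conditions: AlMe3 (3 equiv), Cp2ZrCl2 (0.2 equiv), H2O (1 equiv), CH2Cl2, −30 °C; volatiles off, THF; 13, ZnCl2 (0.3 equiv), Pd(PPh3)4 (5 mol%), 0 °C → rt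
Reagents that add atoms: trimethylaluminium, C[Al](C)C
Why: Cp2ZrCl2 and AlMe3 form a methylzirconocene species polarised by aluminium, which adds methyl and metal syn across C9≡C10 with the metal on the terminal C10 and methyl on C9; exchange to aluminium releases dienylalane 14 and the catalyst (zirconium-catalysed carboalumination). 13 then adds oxidatively to zerovalent palladium with retention, the dienyl group passes from aluminium through zinc to palladium with retention, and reductive elimination forms the C10–C11 bond (Negishi coupling). The closest known reaction type is the methylalumination of conjugated terminal enynes followed by Pd(PPh3)4-catalysed coupling of the alkenylalane with alkenyl iodides, as used for retinoid chains. No ring is closed and no stereocentre is formed; what is set is the E geometry of C9=C10, which follows from syn addition, while C7=C8, C11=C12 and C13=C14 pass through unchanged. Methyl on C9 is secured by the terminal alkyne, and chemoselectivity by the inertness of the C7=C8 alkene and of the ester toward the alane at or below room temperature. The weak point is the tertiary allylic C6–O bond: as a hindered triethylsilyl ether it binds aluminium poorly and is not ionised by zerovalent palladium, and the added water, which generates a more active aluminoxane promoter, lets the carbometalation run at −30 °C at a useful rate.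

Step 13
Reactants: 15 silylated ring-A C20 tetraenoate
Product: 16 silylated ring-A C20 tetraenol ((2E,4E,6E,8E)-3,7-dimethyl-9-[ring A]nona-2,4,6,8-tetraen-1-ol)
Conditions: iBu2AlH, CH2Cl2, −78 °C; aq. potassium sodium tartrate
Reagents that add atoms: none
Why: 1,2-Reduction of the conjugated ester to the primary allylic alcohol; tetraene and silyl ethers are inert at −78 °C.

Step 14
Reactants: 16 silylated ring-A C20 tetraenol
Product: 17 C20 tetraenyl 1-phenyl-1H-tetrazol-5-yl sulfide
Conditions: 1-phenyl-1H-tetrazole-5-thiol, PPh3, iPrO2C–N=N–CO2iPr, THF, 0 °C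
Reagents that add atoms: 1-phenyl-1H-tetrazole-5-thiol, Sc1nnnn1-c1ccccc1
Why: Mitsunobu thioetherification: the primary allylic alcohol is activated as its oxyphosphonium ion and displaced at C15 by the thiolate (SN2); the silylated tertiary oxygens cannot react.

Step 15
Reactants: 17 C20 tetraenyl 1-phenyl-1H-tetrazol-5-yl sulfide
Product: 18 C20 tetraenyl 1-phenyl-1H-tetrazol-5-yl sulfone
Conditions: H2O2 (30 % aq.), (NH4)6Mo7O24·4H2O (10 mol%), EtOH, −10 → 0 °C
Reagents that add atoms: hydrogen peroxide, OO
Why: Molybdate-catalysed peroxide oxidation of sulfide to sulfone; at low temperature the peroxomolybdate should oxidise sulfur much faster than the conjugated tetraene.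

Step 16
Reactants: 5 [(4R)-4-(tert-butyldimethylsilyloxy)-2,6,6-trimethylcyclohex-1-en-1-yl]methanol
Product: 19 [(1R,4S,6R)-4-(tert-butyldimethylsilyloxy)-2,2,6-trimethyl-7-oxabicyclo[4.1.0]heptan-1-yl]methanol (5′,6′-epoxide trans to the C3′ silyloxy group)
Conditions: tBuOOH, Ti(OiPr)4 (10 mol%), D-(−)-diethyl tartrate (12 mol%), 4 Å molecular sieves, CH2Cl2, −20 °C
Reagents that add atoms: tert-butyl hydroperoxide, CC(C)(C)OO
Why: Katsuki–Sharpless asymmetric epoxidation with the enantiomeric tartrate, which should deliver oxygen to the face trans to the C3′ silyloxy group (also the face the substrate prefers), setting C5′ (R) and C6′.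

Step 17
Reactants: 19 [(1R,4S,6R)-4-(tert-butyldimethylsilyloxy)-2,2,6-trimethyl-7-oxabicyclo[4.1.0]heptan-1-yl]methanol
Product: 20 (1S,4S,6R)-4-(tert-butyldimethylsilyloxy)-2,2,6-trimethyl-7-oxabicyclo[4.1.0]heptane-1-carbaldehyde
Conditions: Pr4N[RuO4] (5 mol%), N-methylmorpholine N-oxide, 4 Å molecular sieves, CH2Cl2, rt
Reagents that add atoms: none
Why: Ley–Griffith oxidation of the primary alcohol to the aldehyde under neutral conditions that spare the acid-sensitive tetrasubstituted epoxide; there is no α-hydrogen to epimerise.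

Step 18
Reactants: 20 (1S,4S,6R)-4-(tert-butyldimethylsilyloxy)-2,2,6-trimethyl-7-oxabicyclo[4.1.0]heptane-1-carbaldehyde
Product: 21 (1R,4S,6R)-4-(tert-butyldimethylsilyloxy)-1-ethynyl-2,2,6-trimethyl-7-oxabicyclo[4.1.0]heptane
Conditions: MeC(O)C(N2)P(O)(OMe)2, K2CO3, MeOH, 0 °C → rt
Reagents that add atoms: dimethyl (1-diazo-2-oxopropyl)phosphonate, COP(=O)(OC)C(=[N+]=[N-])C(C)=O
Why: Seyferth–Gilbert homologation with the Ohira–Bestmann reagent: methanolysis frees the diazomethylphosphonate anion, which adds to the aldehyde, loses phosphate and then N2, and rearranges to the terminal alkyne; C5′ and C6′ are not involved.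

Step 19
Reactants: 22 ethyl 3-oxobutanoate
Product: 23 ethyl (2E)-3-[(trifluoromethylsulfonyl)oxy]but-2-enoate
Conditions: Tf2O, aq. Me4NOH, hexane, 5 °C → rt
Reagents that add atoms: trifluoromethanesulfonic anhydride, O=S(=O)(OS(=O)(=O)C(F)(F)F)C(F)(F)F
Why: O-Triflation of the β-keto ester enolate; with the non-coordinating tetramethylammonium counter-ion the enolate reacts in its extended form, which should give the E enol triflate (triflate trans to the ester).

Step 20
Reactants: 21 (1R,4S,6R)-4-(tert-butyldimethylsilyloxy)-1-ethynyl-2,2,6-trimethyl-7-oxabicyclo[4.1.0]heptane; 23 ethyl (2E)-3-[(trifluoromethylsulfonyl)oxy]but-2-enoate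
Product: 24 ethyl (2E)-5-[(1R,4S,6R)-4-(tert-butyldimethylsilyloxy)-2,2,6-trimethyl-7-oxabicyclo[4.1.0]heptan-1-yl]-3-methylpent-2-en-4-ynoate
Conditions: Pd(PPh3)4 (5 mol%), CuI (10 mol%), iPr2NH, THF, rt
Reagents that add atoms: none
Why: Sonogashira coupling (zerovalent palladium with CuI) of the terminal alkyne with the enol triflate forms C8′–C9′ with retention of the E geometry; the epoxide is inert to these conditions.

Step 21
Reactants: 24 ethyl (2E)-5-[(1R,4S,6R)-4-(tert-butyldimethylsilyloxy)-2,2,6-trimethyl-7-oxabicyclo[4.1.0]heptan-1-yl]-3-methylpent-2-en-4-ynoate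
Product: 26 C15 allenic diol ((2E)-5-[(2R,4S)-4-(tert-butyldimethylsilyloxy)-2-hydroxy-2,6,6-trimethylcyclohexylidene]-3-methylpenta-2,4-dien-1-ol; allene axis R; 3′S,5′R,6′R), via aluminium alkoxide 25 (not isolated)
Conditions: iBu2AlH (5 equiv), CH2Cl2, −78 → 0 °C; aq. potassium sodium tartrate
Reagents that add atoms: none
Why: The hydride first reduces the ester to aluminium alkoxide 25; a further equivalent bound to the epoxide oxygen should deliver hydride to C8′ on the side of the breaking C6′–O bond (syn SN2′ reduction of an alkynyl epoxide), turning the C6′ stereocentre into the (6′R) allene axis while the C5′–O bond is kept.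

Step 22
Reactants: 26 C15 allenic diol
Product: 27 (2E)-3-[(2S,6S,7aR)-6-(tert-butyldimethylsilyloxy)-4,4,7a-trimethyl-2,4,5,6,7,7a-hexahydro-1-benzofuran-2-yl]but-2-en-1-ol
Conditions: AgNO3 (0.2 equiv), CaCO3, acetone–H2O, rt, dark
Reagents that add atoms: none
Why: Silver-mediated 5-endo cyclisation of an α-hydroxyallene: AgNO3 activates C7′=C8′ anti to the C5′ hydroxyl, oxygen adds to C8′ in the plane of C5′–C6′–C7′ and protodemetalation gives the 2,5-dihydrofuran, so the axis is copied into C8′ (S, chain cis to the C5′ methyl); the primary hydroxyl cannot reach C8′ across the E C9′=C10′ bond.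

Step 23
Reactants: 27 (2E)-3-[(2S,6S,7aR)-6-(tert-butyldimethylsilyloxy)-4,4,7a-trimethyl-2,4,5,6,7,7a-hexahydro-1-benzofuran-2-yl]but-2-en-1-ol
Product: 28 (2E)-3-[(2S,6S,7aR)-6-(tert-butyldimethylsilyloxy)-4,4,7a-trimethyl-2,4,5,6,7,7a-hexahydro-1-benzofuran-2-yl]but-2-enal
Conditions: MnO2, CH2Cl2, rt
Reagents that add atoms: none
Why: Heterogeneous MnO2 oxidation of the allylic alcohol to the enal under neutral conditions; the doubly allylic ether carbon C8′ is not touched.

Step 24
Reactants: 28 (2E)-3-[(2S,6S,7aR)-6-(tert-butyldimethylsilyloxy)-4,4,7a-trimethyl-2,4,5,6,7,7a-hexahydro-1-benzofuran-2-yl]but-2-enal; 29 ethyl (2E)-4-(diethoxyphosphoryl)-3-methylbut-2-enoate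
Product: 30 ethyl (2E,4E,6E)-7-[(2S,6S,7aR)-6-(tert-butyldimethylsilyloxy)-4,4,7a-trimethyl-2,4,5,6,7,7a-hexahydro-1-benzofuran-2-yl]-3-methylocta-2,4,6-trienoate
Conditions: 29, nBuLi, THF–DMPU, −78 °C; then 28, −78 → 0 °C
Reagents that add atoms: none
Why: Horner–Wadsworth–Emmons olefination: the lithiated phosphonate adds through the carbon next to phosphorus (C12′) and eliminates phosphate to give E at C11′=C12′, and in THF–DMPU the C13′=C14′ bond should come out E; addition at −78 °C keeps the anion from deprotonating C8′.

Step 25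
Reactants: 30 ethyl (2E,4E,6E)-7-[furanoid ring]-3-methylocta-2,4,6-trienoate
Product: 31 (2E,4E,6E)-7-[(2S,6S,7aR)-6-(tert-butyldimethylsilyloxy)-4,4,7a-trimethyl-2,4,5,6,7,7a-hexahydro-1-benzofuran-2-yl]-3-methylocta-2,4,6-trien-1-ol
Conditions: iBu2AlH, CH2Cl2, −78 °C; aq. potassium sodium tartrate
Reagents that add atoms: none
Why: 1,2-Reduction of the trienoate to the allylic alcohol; the neutral tartrate work-up avoids acid at C8′.

Step 26
Reactants: 31 (2E,4E,6E)-7-[furanoid ring]-3-methylocta-2,4,6-trien-1-ol
Product: 32 (2E,4E,6E)-7-[(2S,6S,7aR)-6-(tert-butyldimethylsilyloxy)-4,4,7a-trimethyl-2,4,5,6,7,7a-hexahydro-1-benzofuran-2-yl]-3-methylocta-2,4,6-trienal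
Conditions: MnO2, CH2Cl2, rt, dark
Reagents that add atoms: none
Why: MnO2 oxidation of the polyenylic alcohol to the aldehyde under neutral conditions; no stereocentre is affected.

Step 27
Reactants: 18 C20 tetraenyl 1-phenyl-1H-tetrazol-5-yl sulfone; 32 furanoid C20 trienal
Product: 34 tetrakis-silyl ether of the target (all-E; tBuMe2SiO at C3 and C3′; Et3SiO at C5 and C6), via 15Z isomer 33 (not isolated)
Conditions: 18, NaN(SiMe3)2, THF, −78 °C; 32, −78 → 0 °C; then toluene, 70 °C, dark
Reagents that add atoms: none
Why: Julia–Kocienski olefination: the sulfonyl carbanion of 18 adds to 32, the alkoxide takes over the tetrazole ring (Smiles rearrangement) and loss of SO2 and the tetrazolone forms C15=C15′; the 15Z isomer 33 formed beside the E isomer is the thermally most labile cis form of a carotenoid and should converge on all-E 34 on gentle heating in the dark.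

Step 28
Reactants: 34 tetrakis-silyl ether of the target
Product: 35 (3S,5R,6R,3′S,5′R,8′S)-5′,8′-epoxy-5,6,5′,8′-tetrahydro-β,β-carotene-3,5,6,3′-tetrol (all-E)
Conditions: Bu4NF, THF, 0 °C → rt, dark
Reagents that add atoms: none
Why: Fluoride cleaves all four silyl ethers through Si–F bond formation under non-acidic conditions, so neither the tertiary allylic C6–O bond nor C8′ is exposed to acid.

Compound list

1 | (4R,6R)-4-hydroxy-2,2,6-trimethylcyclohexan-1-one | O=C1C(C)(C)C[C@H](O)C[C@H]1C | starting material
2 | (4R,6R)-4-(tert-butyldimethylsilyloxy)-2,2,6-trimethylcyclohexan-1-one | O=C1C(C)(C)C[C@H](O[Si](C)(C)C(C)(C)C)C[C@H]1C | intermediate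
3 | (4R)-4-(tert-butyldimethylsilyloxy)-2,6,6-trimethylcyclohex-1-en-1-yl trifluoromethanesulfonate | CC1=C(OS(=O)(=O)C(F)(F)F)C(C)(C)C[C@H](O[Si](C)(C)C(C)(C)C)C1 | intermediate
4 | methyl (4R)-4-(tert-butyldimethylsilyloxy)-2,6,6-trimethylcyclohex-1-ene-1-carboxylate | CC1=C(C(=O)OC)C(C)(C)C[C@H](O[Si](C)(C)C(C)(C)C)C1 | intermediate
5 | [(4R)-4-(tert-butyldimethylsilyloxy)-2,6,6-trimethylcyclohex-1-en-1-yl]methanol | CC1=C(CO)C(C)(C)C[C@H](O[Si](C)(C)C(C)(C)C)C1 | intermediate
6 | [(1S,4S,6S)-4-(tert-butyldimethylsilyloxy)-2,2,6-trimethyl-7-oxabicyclo[4.1.0]heptan-1-yl]methanol (epoxide cis to the silyloxy group) | OC[C@]12O[C@@]1(C)C[C@@H](O[Si](C)(C)C(C)(C)C)CC2(C)C | intermediate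
7 | (1S,2R,4S)-4-(tert-butyldimethylsilyloxy)-1-(hydroxymethyl)-2,6,6-trimethylcyclohexane-1,2-diol | OC[C@@]1(O)C(C)(C)C[C@H](O[Si](C)(C)C(C)(C)C)C[C@@]1(C)O | intermediate
8 | tris(triethylsilyl) ether of 7 (Et3SiO at C5, C6 and C7) | CC[Si](CC)(CC)OC[C@@]1(O[Si](CC)(CC)CC)C(C)(C)C[C@H](O[Si](C)(C)C(C)(C)C)C[C@@]1(C)O[Si](CC)(CC)CC | intermediate
9 | (1R,2R,4S)-4-(tert-butyldimethylsilyloxy)-2,6,6-trimethyl-1,2-bis(triethylsilyloxy)cyclohexane-1-carbaldehyde | O=C[C@@]1(O[Si](CC)(CC)CC)C(C)(C)C[C@H](O[Si](C)(C)C(C)(C)C)C[C@@]1(C)O[Si](CC)(CC)CC | intermediate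
10 | (E)-iodoalkene: ring of 9 with (E)-CH=CHI at C6 (3S,5R,6R) | I/C=C/[C@@]1(O[Si](CC)(CC)CC)C(C)(C)C[C@H](O[Si](C)(C)C(C)(C)C)C[C@@]1(C)O[Si](CC)(CC)CC | intermediate
11 | C13 ring enyne: ring of 9 with (E)-CH=CH–C≡CH at C6 (3S,5R,6R) | C#C/C=C/[C@@]1(O[Si](CC)(CC)CC)C(C)(C)C[C@H](O[Si](C)(C)C(C)(C)C)C[C@@]1(C)O[Si](CC)(CC)CC | intermediate
12 | ethyl (2E)-3-methyl-4-oxobut-2-enoate | CCOC(=O)/C=C(C)/C=O | starting material
13 | ethyl (2E,4E)-5-iodo-3-methylpenta-2,4-dienoate | CCOC(=O)/C=C(C)/C=C/I | intermediate
14 | dimethyl[(1E,3E)-2-methyl-4-(ring A)buta-1,3-dienyl]alane; not isolated | C[Al](C)/C=C(\C)/C=C/[C@@]1(O[Si](CC)(CC)CC)C(C)(C)C[C@H](O[Si](C)(C)C(C)(C)C)C[C@@]1(C)O[Si](CC)(CC)CC | intermediate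
15 | ethyl (2E,4E,6E,8E)-3,7-dimethyl-9-[(3S,5R,6R)-silylated ring A]nona-2,4,6,8-tetraenoate | CCOC(=O)/C=C(C)/C=C/C=C(C)/C=C/[C@@]1(O[Si](CC)(CC)CC)C(C)(C)C[C@H](O[Si](C)(C)C(C)(C)C)C[C@@]1(C)O[Si](CC)(CC)CC | intermediate
16 | (2E,4E,6E,8E)-3,7-dimethyl-9-[(3S,5R,6R)-silylated ring A]nona-2,4,6,8-tetraen-1-ol | OC/C=C(C)/C=C/C=C(C)/C=C/[C@@]1(O[Si](CC)(CC)CC)C(C)(C)C[C@H](O[Si](C)(C)C(C)(C)C)C[C@@]1(C)O[Si](CC)(CC)CC | intermediate
17 | 1-phenyl-1H-tetrazol-5-yl sulfide of 16 (sulfur on C15) | c1ccccc1-n1nnnc1SC/C=C(C)/C=C/C=C(C)/C=C/[C@@]2(O[Si](CC)(CC)CC)C(C)(C)C[C@H](O[Si](C)(C)C(C)(C)C)C[C@@]2(C)O[Si](CC)(CC)CC | intermediate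
18 | 1-phenyl-1H-tetrazol-5-yl sulfone corresponding to 17 | c1ccccc1-n1nnnc1S(=O)(=O)C/C=C(C)/C=C/C=C(C)/C=C/[C@@]2(O[Si](CC)(CC)CC)C(C)(C)C[C@H](O[Si](C)(C)C(C)(C)C)C[C@@]2(C)O[Si](CC)(CC)CC | intermediate
19 | [(1R,4S,6R)-4-(tert-butyldimethylsilyloxy)-2,2,6-trimethyl-7-oxabicyclo[4.1.0]heptan-1-yl]methanol (epoxide trans to the silyloxy group) | OC[C@@]12O[C@]1(C)C[C@@H](O[Si](C)(C)C(C)(C)C)CC2(C)C | intermediate
20 | (1S,4S,6R)-4-(tert-butyldimethylsilyloxy)-2,2,6-trimethyl-7-oxabicyclo[4.1.0]heptane-1-carbaldehyde | O=C[C@@]12O[C@]1(C)C[C@@H](O[Si](C)(C)C(C)(C)C)CC2(C)C | intermediate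
21 | (1R,4S,6R)-4-(tert-butyldimethylsilyloxy)-1-ethynyl-2,2,6-trimethyl-7-oxabicyclo[4.1.0]heptane | C#C[C@@]12O[C@]1(C)C[C@@H](O[Si](C)(C)C(C)(C)C)CC2(C)C | intermediate
22 | ethyl 3-oxobutanoate | CCOC(=O)CC(C)=O | starting material
23 | ethyl (2E)-3-[(trifluoromethylsulfonyl)oxy]but-2-enoate | CCOC(=O)/C=C(C)/OS(=O)(=O)C(F)(F)F | intermediate
24 | ethyl (2E)-5-[(1R,4S,6R)-4-(tert-butyldimethylsilyloxy)-2,2,6-trimethyl-7-oxabicyclo[4.1.0]heptan-1-yl]-3-methylpent-2-en-4-ynoate | CCOC(=O)/C=C(C)/C#C[C@@]12O[C@]1(C)C[C@@H](O[Si](C)(C)C(C)(C)C)CC2(C)C | intermediate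
25 | diisobutylaluminium alkoxide of the pent-2-en-4-yn-1-ol corresponding to 24; not isolated | CC(C)C[Al](CC(C)C)OC/C=C(C)/C#C[C@@]12O[C@]1(C)C[C@@H](O[Si](C)(C)C(C)(C)C)CC2(C)C | intermediate
26 | (2E)-5-[(2R,4S)-4-(tert-butyldimethylsilyloxy)-2-hydroxy-2,6,6-trimethylcyclohexylidene]-3-methylpenta-2,4-dien-1-ol, allene axis R (3′S,5′R,6′R) | OC/C=C(\C)C=[C@@]=C1C(C)(C)C[C@H](O[Si](C)(C)C(C)(C)C)C[C@@]1(C)O | intermediate
27 | (2E)-3-[(2S,6S,7aR)-6-(tert-butyldimethylsilyloxy)-4,4,7a-trimethyl-2,4,5,6,7,7a-hexahydro-1-benzofuran-2-yl]but-2-en-1-ol | OC/C=C(\C)[C@@H]1C=C2C(C)(C)C[C@H](O[Si](C)(C)C(C)(C)C)C[C@@]2(C)O1 | intermediate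
28 | (2E)-3-[(2S,6S,7aR)-6-(tert-butyldimethylsilyloxy)-4,4,7a-trimethyl-2,4,5,6,7,7a-hexahydro-1-benzofuran-2-yl]but-2-enal | O=C/C=C(\C)[C@@H]1C=C2C(C)(C)C[C@H](O[Si](C)(C)C(C)(C)C)C[C@@]2(C)O1 | intermediate
29 | ethyl (2E)-4-(diethoxyphosphoryl)-3-methylbut-2-enoate | CCOC(=O)/C=C(\C)CP(=O)(OCC)OCC | starting material
30 | ethyl (2E,4E,6E)-7-[(2S,6S,7aR)-6-(tert-butyldimethylsilyloxy)-4,4,7a-trimethyl-2,4,5,6,7,7a-hexahydro-1-benzofuran-2-yl]-3-methylocta-2,4,6-trienoate | CCOC(=O)/C=C(C)/C=C/C=C(\C)[C@@H]1C=C2C(C)(C)C[C@H](O[Si](C)(C)C(C)(C)C)C[C@@]2(C)O1 | intermediate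
31 | (2E,4E,6E)-7-[(2S,6S,7aR)-6-(tert-butyldimethylsilyloxy)-4,4,7a-trimethyl-2,4,5,6,7,7a-hexahydro-1-benzofuran-2-yl]-3-methylocta-2,4,6-trien-1-ol | OC/C=C(C)/C=C/C=C(\C)[C@@H]1C=C2C(C)(C)C[C@H](O[Si](C)(C)C(C)(C)C)C[C@@]2(C)O1 | intermediate
32 | (2E,4E,6E)-7-[(2S,6S,7aR)-6-(tert-butyldimethylsilyloxy)-4,4,7a-trimethyl-2,4,5,6,7,7a-hexahydro-1-benzofuran-2-yl]-3-methylocta-2,4,6-trienal | O=C/C=C(C)/C=C/C=C(\C)[C@@H]1C=C2C(C)(C)C[C@H](O[Si](C)(C)C(C)(C)C)C[C@@]2(C)O1 | intermediate
33 | 15Z isomer of 34; not isolated | CC(/C=C/C=C(C)/C=C/[C@@]1(O[Si](CC)(CC)CC)C(C)(C)C[C@H](O[Si](C)(C)C(C)(C)C)C[C@@]1(C)O[Si](CC)(CC)CC)=C\C=C/C=C(C)/C=C/C=C(\C)[C@@H]1C=C2C(C)(C)C[C@H](O[Si](C)(C)C(C)(C)C)C[C@@]2(C)O1 | intermediate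
34 | 3,3′-bis(tert-butyldimethylsilyl) 5,6-bis(triethylsilyl) ether of 35 (all-E) | CC(/C=C/C=C(C)/C=C/[C@@]1(O[Si](CC)(CC)CC)C(C)(C)C[C@H](O[Si](C)(C)C(C)(C)C)C[C@@]1(C)O[Si](CC)(CC)CC)=C\C=C\C=C(C)\C=C\C=C(/C)[C@@H]1C=C2C(C)(C)C[C@H](O[Si](C)(C)C(C)(C)C)C[C@@]2(C)O1 | intermediate
35 | (3S,5R,6R,3′S,5′R,8′S)-5′,8′-epoxy-5,6,5′,8′-tetrahydro-β,β-carotene-3,5,6,3′-tetrol (all-E) | CC(/C=C/C=C(C)/C=C/[C@@]1(O)C(C)(C)C[C@H](O)C[C@@]1(C)O)=C\C=C\C=C(C)\C=C\C=C(/C)[C@@H]1C=C2C(C)(C)C[C@H](O)C[C@@]2(C)O1 | target

Total step count: 28. Longest linear sequence: 16 steps (steps 1–10, 12–15, 27 and 28 from 1; the furanoid branch, steps 1–4, 16–18, 20–26, 27 and 28, is equally long).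

Least certain steps

Step 12 (key step). Most likely to go wrong: ionisation or desilylation at the tertiary allylic C6–O bond under the aluminium and zirconium Lewis acids, because the cation at C6 is conjugated with the enyne; next in likelihood is attack of the alane on the ester. Fallback: the chain is joined at C8–C9 instead, without any aluminium or zirconium reagent. The (E)-iodoalkene 10 is coupled (Stille coupling; Pd2(dba)3, AsPh3, N-methylpyrrolidone, rt) with ethyl (2E,4E,6E)-3-methyl-7-(tributylstannyl)octa-2,4,6-trienoate F1. F1 is prepared from (E)-3-(tributylstannyl)but-2-enal F2 and 29 by the olefination used in step 24. This fallback sets out from 10 and comes back at 15.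

Step 5. Most likely to go wrong: poor facial selectivity, because the tartrate has to overrule the substrate's own preference for the face trans to the C3 silyloxy group (mismatched pairing). Fallback: the matched epoxy alcohol 19 is heated with aqueous NaOH in tert-butanol. The C7 alkoxide displaces the epoxide oxygen at C6 with inversion (Payne rearrangement) to give the spiro 6,7-epoxide with free C5–OH F3, which is not isolated because hydroxide opens it at the primary C7. C5–O is retained and C6–O inverted, which is the arrangement of 7. This fallback sets out from 19 and comes back at 7, bypassing steps 5 and 6.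

Step 6. Most likely to go wrong: ionisation at C5 before water arrives (loss of inversion, elimination to allylic alcohols, ring contraction), or acid cleavage of the secondary silyl ether. Fallback: an internal oxygen nucleophile replaces water. 6 is benzoylated (BzCl, pyridine) to the epoxy benzoate F4. BF3·OEt2 in CH2Cl2 at −40 °C makes the benzoate carbonyl oxygen attack C5 with inversion through a six-membered dioxanylium ion, and aqueous quench gives the C7 monobenzoate of the triol F5. K2CO3 in methanol then removes the benzoate. This fallback sets out from 6 and comes back at 7.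

Step 21. Most likely to go wrong: hydride delivery with the opposite sense or with low selectivity, which would give the epimeric allene axis and, after step 22, the C8′ epimer; over-reduction of the enyne is a lesser risk. Fallback: ring C is closed without an allene. 20 is olefinated with 29 (conditions of step 24) to the C15 epoxy dienoate F6. A trace of acid (HCl in CHCl3, 0 °C) induces the epoxide-to-furanoid rearrangement, giving both C8′ epimers, from which the 8′S furanoid ester F7 is separated by chromatography. iBu2AlH then reduces F7 to the alcohol. This fallback sets out from 20 and comes back at 27.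

Step 27. Most likely to go wrong: low E selectivity at C15=C15′ with incomplete thermal convergence, or base-induced damage to the polyenal. Fallback: a Wittig condensation. 16 is converted with Ph3P·HBr (MeOH, 0 °C) into the C20 triphenylphosphonium bromide F8. F8 is condensed with 32 (NaOMe, CH2Cl2–MeOH, 0 °C) and the product is equilibrated thermally as in step 27. This fallback sets out from 16 and comes back at 34.

## Further compounds

F1 | step 12 | ethyl (2E,4E,6E)-3-methyl-7-(tributylstannyl)octa-2,4,6-trienoate | CCOC(=O)/C=C(C)/C=C/C=C(\C)[Sn](CCCC)(CCCC)CCCC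
F2 | step 12 | (2E)-3-(tributylstannyl)but-2-enal | O=C/C=C(\C)[Sn](CCCC)(CCCC)CCCC
F3 | step 5 | spiro 6,7-epoxide with free C5–OH (C6–O cis to the C3 silyloxy group); not isolated | C1O[C@@]12C(C)(C)C[C@H](O[Si](C)(C)C(C)(C)C)C[C@@]2(C)O
F4 | step 6 | benzoate of 6 | O=C(OC[C@]12O[C@@]1(C)C[C@@H](O[Si](C)(C)C(C)(C)C)CC2(C)C)c1ccccc1
F5 | step 6 | C7 monobenzoate of 7 | O=C(OC[C@@]1(O)C(C)(C)C[C@H](O[Si](C)(C)C(C)(C)C)C[C@@]1(C)O)c1ccccc1
F6 | step 21 | ethyl (2E,4E)-5-[(1S,4S,6R)-4-(tert-butyldimethylsilyloxy)-2,2,6-trimethyl-7-oxabicyclo[4.1.0]heptan-1-yl]-3-methylpenta-2,4-dienoate | CCOC(=O)/C=C(C)/C=C/[C@@]12O[C@]1(C)C[C@@H](O[Si](C)(C)C(C)(C)C)CC2(C)C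
F7 | step 21 | ethyl (2E)-3-[(2S,6S,7aR)-6-(tert-butyldimethylsilyloxy)-4,4,7a-trimethyl-2,4,5,6,7,7a-hexahydro-1-benzofuran-2-yl]but-2-enoate | CCOC(=O)/C=C(\C)[C@@H]1C=C2C(C)(C)C[C@H](O[Si](C)(C)C(C)(C)C)C[C@@]2(C)O1
F8 | step 27 | triphenylphosphonium bromide derived from 16 (phosphorus on C15) | [Br-].c1ccccc1[P+](c1ccccc1)(c1ccccc1)C/C=C(C)/C=C/C=C(C)/C=C/[C@@]2(O[Si](CC)(CC)CC)C(C)(C)C[C@H](O[Si](C)(C)C(C)(C)C)C[C@@]2(C)O[Si](CC)(CC)CC
A1 | alternative 1 | tert-butyldimethylsilyl ether of (2,6,6-trimethylcyclohexa-1,3-dien-1-yl)methanol | CC1=C(CO[Si](C)(C)C(C)(C)C)C(C)(C)CC=C1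
A2 | alternative 1 | C3,C6-endoperoxide (2,3-dioxabicyclo[2.2.2]octene) | CC1=C[C@@H]2CC(C)(C)[C@@]1(CO[Si](C)(C)C(C)(C)C)OO2
A3 | alternative 2 | C15 allenol, C11′ tert-butyldimethylsilyl ether of 26 | CC(C)(C)[Si](C)(C)OC/C=C(\C)C=[C@@]=C1C(C)(C)C[C@H](O[Si](C)(C)C(C)(C)C)C[C@@]1(C)O
A4 | alternative 2 | C15 furanoid bis-silyl ether | CC(C)(C)[Si](C)(C)OC/C=C(\C)[C@@H]1C=C2C(C)(C)C[C@H](O[Si](C)(C)C(C)(C)C)C[C@@]2(C)O1
A5 | alternative 3 | tert-butyl carbonate of 6 | CC(C)(C)OC(=O)OC[C@]12O[C@@]1(C)C[C@@H](O[Si](C)(C)C(C)(C)C)CC2(C)C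
A6 | alternative 3 | 5,7-cyclic carbonate with free C6 hydroxyl | O=C1OC[C@@]2(O)C(C)(C)C[C@H](O[Si](C)(C)C(C)(C)C)C[C@@]2(C)O1
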